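The readings are simulated on assumed constants, noise included.

We decide to treat each portion of substrate as its own first-order decay, with a constant proportional to the catalyst charged, and to test whether one number can carry every flask.

| flask | substrate | reagent | free catalyst | remark | time |
|---|---|---|---|---|---|
| summer | 1.2 M (in portions, 4) | 1.8 equiv | 0.073 mol% | run made earlier; portions every 15 min |  |
| spring | 1.2 M (in portions, 4) | 1.8 equiv | 1 mol% | run made earlier; portions every 15 min |  |
| ash | 1.2 M (in portions, 4) | 1.80 equiv | 0.4 mol% | the portions of substrate follow each other after 15 min, the first at the start | 1.0 h |
| oak | 1.2 M (in portions, 4) | 1.80 equiv | 0.1 mol% | the portions of substrate follow each other after 15 min, the first at the start | 1.0 h |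
| larch | 1.2 M (in portions, 4) | 1.80 equiv | 0.6 mol% | the portions of substrate follow each other after 15 min, the first at the start | 1.0 h |
| elm | 1.2 M (in portions, 4) | 1.80 equiv | 0.05 mol% | the portions of substrate follow each other after 15 min, the first at the start | 1.0 h |
| cedar | 1.2 M (in portions, 4) | 1.80 equiv | 0.8 mol% | the portions of substrate follow each other after 15 min, the first at the start | 1.0 h |
| alder | 1.2 M (in portions, 4) | 1.80 equiv | 0.2 mol% | the portions of substrate follow each other after 15 min, the first at the start | 1.0 h |

| run | time / min | target / % |
|---|---|---|
| summer | 1.50 | 0 |
| summer | 5.00 | 0 |
| summer | 8.00 | 2 |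
| summer | 12.0 | 4 |
| summer | 20.0 | 6 |
| summer | 25.0 | 4 |
| summer | 30.0 | 6 |
| spring | 1.50 | 1 |
| spring | 5.00 | 7 |
| spring | 8.00 | 13 |
| spring | 12.0 | 14 |
| spring | 20.0 | 26 |
| spring | 25.0 | 35 |
| spring | 30.0 | 33 |

(standard deviation of a reading: 2 percentage points)

- percent here means substrate units held: one self-condensation product counts as two
- steps that have been proposed: reagent + free catalyst -> catalyst intermediate A; catalyst intermediate A -> catalyst intermediate B; substrate + catalyst intermediate B -> catalyst intermediate C; catalyst intermediate C <-> catalyst intermediate D; catalyst intermediate D <-> free catalyst + target; 2 substrate -> self-condensation product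

* the flasks by amount of target, in percent of the substrate charged, highest first, at 1.0 h (ash / oak / larch / elm / cedar / alder)
* the amount of target, in percent of the substrate charged of the flask you put first, at 1.0 h
* the amount of target, in percent of the substrate charged of the flask you put last, at 1.0 h

May we do this? Free catalyst is given back at each turn, so we freeze its total. Each target takes one reagent, and 1.80 equiv is charged, so reagent covers the substrate, but it falls as target forms. Holding it at its charge is therefore an approximation, and we make it knowingly. With it, the loss of substrate is pseudo-first-order.

What is the constant? At 30.0 min in the spring run, the first portion has aged two intervals, the second one, and the third has just arrived. The reading of 33% then means that a fraction 0.464 survives each 15 min interval, a constant of 0.0511 min⁻¹. Dividing by the catalyst concentration gives 4.26 L mol⁻¹ min⁻¹. This is the specific rate, the first-order constant of substrate per unit of catalyst charged. It is a reading, and it carries the scatter of 2 percentage points.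

Does it hold at low loading? In the summer run it leaves 0.946 per interval, so we reckon 4.01% at 30.0 min. The reading is 6%, so we keep the constant.

What follows? Cedar has the highest loading, and elm the lowest, so the order is that of the loadings. With portions aged one to four intervals, cedar keeps 0.541 per interval and reaches 73.0%. Elm keeps 0.962 and reaches 9.06%.

The forecast gives cedar > larch > ash > alder > oak > elm, with 56% and 8%. Its ground: “Target should therefore rise steadily with loading”. Its order is ours, but its top lies below our number. That top is what a first-order curve to completion through the last spring reading gives.

The simulation gives cedar > larch > ash > alder > oak > elm, with 70.8% for cedar and 9.65% for elm.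

    reagent + free catalyst → catalyst intermediate A (k = 10.0 L mol⁻¹ min⁻¹)
    catalyst intermediate A → catalyst intermediate B (k = 23.0 min⁻¹)
    substrate + catalyst intermediate B → catalyst intermediate C (k = 7.70 L mol⁻¹ min⁻¹)
    catalyst intermediate C ⇌ catalyst intermediate D (K = 1.10, k = 1100 min⁻¹)
    catalyst intermediate D ⇌ free catalyst + target (K = 0.380 M, k = 650 min⁻¹)
    2 substrate → self-condensation product (k = 6.40 × 10⁻⁶ L mol⁻¹ min⁻¹)

So the order stands, and the specific rate lands close at both ends, while the forecast's top is 15 points low. The neighbouring flask is cedar with 3.2 mol% of free catalyst. The same specific rate leaves 0.0859 per interval, so we reckon 97.7%. That flask holds 98.5% target at 1.0 h, with 1.25% of the substrate left.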